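Start from the unit: a percent here is a percent of the substrate charged, and a target or an isomer of the product counts as two, so the substrate left and what it has become add up to the whole charge. You can therefore work with the fraction left.

| setting | midnight | dawn | flask |
|---|---|---|---|
| substrate | 5.0 × 10⁻⁴ M | 2.5 × 10⁻⁴ M | 5.0 × 10⁻⁴ M |
| remark | the very flask that is asked about, followed so far | run made earlier |  |
| time |  |  | 8.0 min |

| run | time / min | substrate / % | target / % |
|---|---|---|---|
| midnight | 1.00 | 64.6 | 21.5 |
| midnight | 2.00 | 64.9 | 22.6 |
| midnight | 3.00 | 64.5 | 22.5 |
| midnight | 4.00 | 64.3 | 22.0 |
| dawn | 0.667 | 77.5 | 14.2 |
| dawn | 2.00 | 75.4 | 15.2 |
| dawn | 4.00 | 75.8 | 14.9 |
| dawn | 6.00 | 76.2 | 15.2 |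

(readings scatter by 0.3 percentage points)

- in percentages every species weighs as the substrate in it: one target or isomer of the product counts as two
- the numbers in the tables scatter with a standard deviation of 0.3 percentage points
- reactions considered so far: target <-> isomer of the product; 2 substrate <-> target
- the reaction counts as stopped when no species that holds the substrate changes by six tenths of a point or more over the second half of the time

* at 8.0 min, what has stopped the reaction, if anything has (all of the substrate has reacted / it is still moving / forward and back rates have come level)
* share of the substrate used up at 8.0 min
* target at 8.0 min, in percent of the substrate charged

Take the main step first, two substrate to one target. The later dawn readings average 75.8% substrate and 15.1% target, so in the dawn run target concentration over substrate concentration squared reads 526 /M. Reckoned for the asked flask with this one step and no isomer, the fraction left plus a factor of 0.526 times its square makes up the charge, which gives a fraction left of 72.4%.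

Now add the isomer. The dawn remainder, 9.10%, which I take as isomer, stands to target as 0.603, and that exchange goes one for one, so I carry the ratio over to the asked flask. Both products then grow with the square of the fraction left. From dawn, 1680 /M is the share used up divided by the square of the fraction left and by the charge: the plateau number, an apparent equilibrium constant. For the asked flask, plateau number times charge is 0.842, so the fraction left falls to 64.7%. That means 35.3% used up and, at dawn's share of target among the products, 22.0% target.

The rest is time. The midnight readings of this same flask stay between 64.3% and 64.9% substrate from 1.00 min to 4.00 min, and my figure for the fraction left came from the dawn run and not from these readings, so I commit to a balanced plateau at 8.0 min.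

The forecast says forward and back rates have come level, with 35.4% used up and 22.3% target: “So the two reversible steps have balanced”. My dawn reckoning lies 0.30 percentage points below it in target.

The flask gives forward and back rates have come level, with 35.4% used up and 22.1% target, and over the second half of the time its shares move by 0 points.

    target ⇌ isomer of the product (K = 0.600, k = 0.320 /s)
    2 substrate ⇌ target (K = 530 /M, k = 33.0 /M/s)

Put the plateau number to a neighbour flask charged with 8.5 × 10⁻⁴ M, read at the same time: plateau number times charge is 1.43, which gives a fraction left of 55.7%. That neighbour flask stands at 55.5% substrate.

Readings and results stem from a simulated flask with constants of no real substance; scatter was added.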